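# Proposed synthesis of the target (20)

## The problem

Target 20 is a flavonol: a benzo-fused γ-pyranone (rings A and C) with a catechol-derived ring B at C2. It has no stereocentre, so nothing has to be controlled in space. The difficulty lies in its five oxygen substituents, which fall into three classes: O3 is acetylated, O5 is a free phenol, and O7, O3' and O4' are sulfate monoesters. Direct acetylation or sulfation of the parent pentahydroxyflavone cannot tell O3 from O7 and O4', so O3 has to enter the synthesis already distinguished from the phenolic oxygens. The three aryl sulfates are polar, acid-labile and hard to purify, so they must come last. The 3-acetate is an enol ester that is lost to hydroxide, alkoxide or amine nucleophiles, so it must go on late and then be kept away from base. The C5 hydroxyl is held by a strong hydrogen bond to the C4 carbonyl, which makes it the least reactive phenol and allows it to stay free without a protecting group of its own. The feature that opens the key step lies in ring A: C8a carries the ring oxygen O1, its neighbour C4a carries the C4 carbonyl, and C5 (next to C4a) and C7 bear oxygen. This is the pattern left when a nucleophile and then an acyl group add across the triple bond of a 3,5-dialkoxybenzyne.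

## Retrosynthesis

**Sulfates (20 to 19).** The three S–O bonds of 20 are cut first, which leads back to quercetin 3-acetate 19. Sulfation is placed last because no later step would tolerate three sulfate monoesters. It needs no protecting group at O5, since the chelated C5 hydroxyl resists sulfur trioxide–amine complexes. The forward reaction must drive the catechol pair to the disulfate and must not touch the acetate.

**Protecting groups (19 to 16).** The four phenols of 19 are traced back to benzyl ethers in 18, which come off together by hydrogenolysis under neutral conditions that the enol acetate survives. The acetate of 18 is cut back to flavonol 17, in which O3 is the only free hydroxyl, so acetylation needs no selectivity. Flavonol 17 comes from the methoxymethyl ether 16. The acetal at O3 is cleaved by mild acid that leaves benzyl ethers alone, and it tolerates the base and fluoride used earlier.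

**Ring C (16 to 6 and 12).** Ring C of 16 is opened at O1–C8a and C4–C4a. This gives aryne precursor 6 (which releases 3,5-bis(benzyloxy)benzyne 14) and α-alkoxy β-ketoester 12, whose cesium enolate 13 is to add through oxygen and then be acylated by its own ester via aryl anion 15.
- The neighbouring cuts are O1–C2 with C4–C4a (phenol plus ketoester), C2–C3 with C3–C4 (ylide linchpin), and the linear route through a 2-hydroxyaryl ketone.
- Against these, this cut forms both bonds from ring A to ring C in one flask, takes O1 from the ketoester and brings O3 in at the right oxidation level, already protected differently from the phenols.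
- Both precursors are simple, and each is three steps from a catalogue chemical.
- The forward reaction must add the nucleophile meta to the flanking benzyloxy group of the aryne, and the enolate must react at oxygen and not at carbon.

**Ketoester (12 to 8 and 10).** Ketoester 12 is cut at the bond between its α-carbon and the ketone carbon (the later C2–C3 bond), giving the lithium enolate 11 of methyl (methoxymethoxy)acetate 8 and acid chloride 10. Ester 8 comes from methyl glycolate 7 and acid chloride 10 from 3,4-bis(benzyloxy)benzoic acid 9. The crossed Claisen acylation must stop after one acylation.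

**Aryne precursor (6 to 1).** Triflate 6 is cut at the O–S bond and the C–Si bond. The silyl group is traced to the oxygen of silyl ether 3, from which it migrates to carbon (aryllithium 4 to phenoxide 5) after bromine–lithium exchange. Silyl ether 3 comes from bromophenol 2, and 2 from 3,5-bis(benzyloxy)phenol 1. The only demand is bromination ortho to the hydroxyl and not at C4 between the two ethers.

## Roads not taken

**Alternative 1:** The cut runs through ring A itself. The C4a–C8a bond is broken and the aromatic ring is unfolded into the triketo ester methyl (E)-9-[3,4-bis(benzyloxy)phenyl]-3,5,7-trioxonon-8-enoate A2.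
- *Forward key step:* base makes the methylene next to the cinnamoyl ketone attack the ester carbon. The ring aromatises to the chalcone (E)-3-[3,4-bis(benzyloxy)phenyl]-1-(2,4,6-trihydroxyphenyl)prop-2-en-1-one A1.
- *Merits:* it follows the biosynthesis, draws the three oxygens of ring A from carbonyl groups, and uses a condensation of a known type that needs no special aryne precursor.
- *Weak points:* A2 must be assembled by polyanion chemistry and can cyclise in other ways (aldol closure to a resorcylate, lactonisation to a hydroxypyranone). A1 is only a chalcone, so ring C remains to be closed and C3 oxidised, and alkaline peroxide cyclisation of chalcones with a 6'-oxygen tends to give aurones. A1 also shows three free phenols with no distinction between the later O5 and O7.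
- *Comparison:* this road is better in the cost of its materials and in resting on a known ring closure. The chosen plan sets against it that step 7 delivers all five oxygens in their final three classes in a single compound, whereas this road leaves the differentiation and the C3 oxidation to a long endgame.

**Alternative 2:** The cuts are C3–C4 and C2=C3, with C3 supplied as a one-carbon ylide.
- *Forward key step:* the salicyloyl chloride 2,4-bis(benzyloxy)-6-{[3,4-bis(benzyloxy)benzoyl]oxy}benzoyl chloride A4 acylates [2-(trimethylsilyl)ethoxy]methylenetriphenylphosphorane A5. The acyl ylide then olefinates the aryl ester carbonyl intramolecularly to give 5,7-bis(benzyloxy)-2-[3,4-bis(benzyloxy)phenyl]-3-[2-(trimethylsilyl)ethoxy]chromen-4-one A3.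
- *Merits:* ylide acylation and intramolecular Wittig olefination of an ester to a chromone are both known reaction types. O3 arrives protected by a group that fluoride removes without touching benzyl ethers.
- *Weak points:* A4 is a 2,6-disubstituted benzoyl chloride with an acyl-transfer-prone aryl ester beside it. The parent hydroxy acid of A4 takes several steps to make. A5 is needed in twofold amount or with an extra base. Olefination of an ester by a stabilised acyl ylide needs heat, and a stoichiometric phosphorus by-product has to be removed.
- *Comparison:* in mechanistic risk this road is better than the chosen one, because no bond formation is without precedent. The chosen plan sets against it greater convergence, a shorter way to the ring A building block, and a ring closure that needs no activated acyl derivative of a crowded benzoic acid.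

**Alternative 3:** The cuts are C4–C4a and O1–C2.
- *Forward key step:* phloroglucinol A7 and ethyl 3-[3,4-bis(benzyloxy)phenyl]-3-oxopropanoate A8 are heated without catalyst to give 2-[3,4-bis(benzyloxy)phenyl]-5,7-dihydroxychromen-4-one A6.
- *Merits:* this is the shortest way to the flavone skeleton. It uses a commodity phenol without protecting groups, and A6 has the C5 hydroxyl free and the C7 hydroxyl selectively addressable.
- *Weak points:* A6 lacks O3. C3–H must be oxidised later, which adds protection of O5 and O7 and an oxidation of an electron-rich flavone bearing benzylic C–H bonds. The condensation needs temperatures well above 200 °C, which the benzyl ethers of A8 may not survive. Drift towards acid catalysis turns the ketoester towards the isomeric coumarin.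
- *Comparison:* this road is as good or better in step count and in the certainty of ring formation. The chosen plan sets against it that O3 is built in at the correct oxidation level and already distinguished, so no late C–H oxidation is needed.

Key step: step 7

## Route

Assumption: aryl hydrogen sulfates are made and kept as salts, so 20 is to be obtained as its tris(triethylammonium) salt and is written in the neutral acid form of the target.

Step 1
Reactants: 1 3,5-bis(benzyloxy)phenol
Product: 2 3,5-bis(benzyloxy)-2-bromophenol
Conditions: NBS (1.0 equiv), i-Pr2NH (cat.), CH2Cl2, −78 to 0 °C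
Reagents that add atoms: N-bromosuccinimide, O=C1CCC(=O)N1Br
Why: Electrophilic aromatic bromination; the N-bromoamine formed from the catalyst is delivered by hydrogen bonding to the position ortho to the hydroxyl (C2, identical with C6 by symmetry) rather than to the more hindered C4 between the two benzyloxy groups, and one equivalent at low temperature should limit a second bromination.

Step 2
Reactants: 2 3,5-bis(benzyloxy)-2-bromophenol
Product: 3 [3,5-bis(benzyloxy)-2-bromophenoxy]trimethylsilane
Conditions: HN(SiMe3)2, THF, 70 °C; evaporation
Reagents that add atoms: hexamethyldisilazane, C[Si](C)(C)N[Si](C)(C)C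
Why: O-Silylation of a phenol by a silazane, driven by loss of ammonia; the moisture-sensitive silyl ether is taken on after removal of volatiles.

Step 3
Reactants: 3 [3,5-bis(benzyloxy)-2-bromophenoxy]trimethylsilane
Product: 6 3,5-bis(benzyloxy)-2-(trimethylsilyl)phenyl trifluoromethanesulfonate, via aryllithium 4 (not isolated), via lithium phenoxide 5 (not isolated)
Conditions: n-BuLi, THF, −100 to −78 °C; then Tf2O, −100 to −78 °C
Reagents that add atoms: trifluoromethanesulfonic anhydride, O=S(=O)(OS(=O)(=O)C(F)(F)F)C(F)(F)F
Why: Bromine–lithium exchange outruns deprotonation of the benzylic ethers at this temperature; aryllithium 4 takes the silyl group from the neighbouring oxygen in a 1,3-retro-Brook shift, and phenoxide 5 is triflated in the same flask, the standard entry to ortho-silylaryl triflates.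

Step 4
Reactants: 7 methyl glycolate
Product: 8 methyl 2-(methoxymethoxy)acetate
Conditions: MOMCl, i-Pr2NEt, CH2Cl2, 0 °C to rt
Reagents that add atoms: chloromethyl methyl ether, COCCl
Why: O-Alkylation of a primary alcohol by an α-chloro ether under amine base (acetal formation); the methyl ester is untouched.

Step 5
Reactants: 9 3,4-bis(benzyloxy)benzoic acid
Product: 10 3,4-bis(benzyloxy)benzoyl chloride
Conditions: (COCl)2, DMF (cat.), CH2Cl2, 0 °C to rt; evaporation
Reagents that add atoms: oxalyl chloride, O=C(Cl)C(=O)Cl
Why: Acid chloride formation through the chloroiminium species generated from DMF; benzyl ethers are inert and the crude chloride is used directly.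

Step 6
Reactants: 8 methyl 2-(methoxymethoxy)acetate; 10 3,4-bis(benzyloxy)benzoyl chloride
Product: 12 methyl 3-[3,4-bis(benzyloxy)phenyl]-2-(methoxymethoxy)-3-oxopropanoate (racemic), via lithium enolate 11 (not isolated)
Conditions: 8 (2.1 equiv), LiN(SiMe3)2 (2.1 equiv), THF, −78 °C; then 10, −78 to −20 °C; aq. NH4Cl
Reagents that add atoms: none
Why: Crossed Claisen acylation of an ester enolate by an acid chloride; the second equivalent of enolate 11 takes up the acidic proton of 12 and so guards against double acylation, and −78 °C suppresses self-condensation of the α-alkoxy enolate. The new stereocentre is racemic, enolisable and removed in step 7.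

Step 7
Reactants: 6 3,5-bis(benzyloxy)-2-(trimethylsilyl)phenyl trifluoromethanesulfonate; 12 methyl 3-[3,4-bis(benzyloxy)phenyl]-2-(methoxymethoxy)-3-oxopropanoate
Product: 16 5,7-bis(benzyloxy)-2-[3,4-bis(benzyloxy)phenyl]-3-(methoxymethoxy)chromen-4-one, via cesium enolate 13 (not isolated), via aryne 14 (not isolated), via arylcesium adduct 15 (not isolated)
Conditions: 6 (1.3 equiv), CsF (4 equiv), THF, 65 °C
Reagents that add atoms: none
Why: Proposed new method: fluoride removes the trimethylsilyl group of 6 and triflate leaves, which gives 3,5-bis(benzyloxy)benzyne 14, while CsF also converts 12 into the chelated cesium enolate 13. The ketone-derived enolate oxygen adds to the aryne carbon meta to the flanking benzyloxy group (O1–C8a), the more electrophilic terminus of the distorted aryne, so that the aryl anion of 15 lies ortho to that benzyloxy group, where the C–O dipole stabilises it. Because 13 is chelated, the new aryloxy group and the ester stand cis on the C2=C3 double bond, and the anion attacks the ester carbonyl in a 6-exo-trig acyl substitution that closes ring C (C4–C4a) and expels methoxide. The closest known reaction types are the CsF-mediated annulation of arynes by salicylate esters to xanthones, which shows the same oxygen attack followed by acyl trapping, and the acyl-alkylation of arynes by beta-ketoesters, which shows the competing carbon attack. No stereocentre is formed. Two selectivities are needed: the site of attack on the aryne, which the 3-alkoxy substituent secures and which maps onto the C5 and C7 oxygens, and oxygen over carbon attack of the ambident enolate. The latter is to be favoured by the fully substituted enolate carbon flanked by aryl ketone, ester and alkoxy groups, by the loosely bound cesium counter-ion, and by THF, which does not protonate the aryl anion before it cyclises.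

Step 8
Reactants: 16 5,7-bis(benzyloxy)-2-[3,4-bis(benzyloxy)phenyl]-3-(methoxymethoxy)chromen-4-one
Product: 17 5,7-bis(benzyloxy)-2-[3,4-bis(benzyloxy)phenyl]-3-hydroxychromen-4-one
Conditions: HCl (3 M aq., few equiv), MeOH/THF, 50 °C
Reagents that add atoms: none
Why: Acid-catalysed acetal exchange with methanol removes the methoxymethyl group; these conditions lie well below those needed to cleave a benzyl aryl ether, the 5-O-benzyl group included.

Step 9
Reactants: 17 5,7-bis(benzyloxy)-2-[3,4-bis(benzyloxy)phenyl]-3-hydroxychromen-4-one
Product: 18 5,7-bis(benzyloxy)-2-[3,4-bis(benzyloxy)phenyl]-4-oxochromen-3-yl acetate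
Conditions: Ac2O, pyridine, DMAP (cat.), CH2Cl2, 0 °C to rt
Reagents that add atoms: acetic anhydride, CC(=O)OC(C)=O
Why: DMAP-catalysed acylation of the only free hydroxyl, so no selectivity is required.

Step 10
Reactants: 18 5,7-bis(benzyloxy)-2-[3,4-bis(benzyloxy)phenyl]-4-oxochromen-3-yl acetate
Product: 19 2-(3,4-dihydroxyphenyl)-5,7-dihydroxy-4-oxochromen-3-yl acetate (quercetin 3-acetate)
Conditions: H2 (1 atm), Pd/C (10 % Pd on carbon), THF/EtOAc, rt
Reagents that add atoms: none
Why: Hydrogenolysis of four benzyl aryl ethers in a neutral, alcohol-free medium that cannot transesterify the enol acetate; the C2=C3 bond of the flavone, a vinylogous ester conjugated to two arenes, should not be reduced at this pressure.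

Step 11
Reactants: 19 2-(3,4-dihydroxyphenyl)-5,7-dihydroxy-4-oxochromen-3-yl acetate
Product: 20 5-hydroxy-4-oxo-7-(sulfooxy)-2-[3,4-bis(sulfooxy)phenyl]chromen-3-yl acetate
Conditions: SO3·NEt3 (excess), DMA, 65 °C; Sephadex LH-20 (tris(triethylammonium) salt)
Reagents that add atoms: sulfur trioxide–triethylamine complex, CC[N+](CC)(CC)S(=O)(=O)[O-]
Why: O-Sulfation of phenols by a sulfur trioxide–amine complex; the three non-chelated phenols react, the second oxygen of the catechol under forcing excess, while the C5 hydroxyl, hydrogen-bonded to the C4 carbonyl, should stay free as it does in exhaustive sulfation of polyhydroxyflavones. No hydroxide or alkoxide is present, so the acetate should be kept.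

## Compound list

1 | 3,5-bis(benzyloxy)phenol | Oc1cc(OCc2ccccc2)cc(OCc2ccccc2)c1 | starting material
2 | 3,5-bis(benzyloxy)-2-bromophenol | Oc1cc(OCc2ccccc2)cc(OCc2ccccc2)c1Br | intermediate
3 | [3,5-bis(benzyloxy)-2-bromophenoxy]trimethylsilane | C[Si](C)(C)Oc1cc(OCc2ccccc2)cc(OCc2ccccc2)c1Br | intermediate
4 | {2,4-bis(benzyloxy)-6-[(trimethylsilyl)oxy]phenyl}lithium (not isolated) | C[Si](C)(C)Oc1cc(OCc2ccccc2)cc(OCc2ccccc2)c1[Li] | intermediate
5 | lithium 3,5-bis(benzyloxy)-2-(trimethylsilyl)phenoxide (not isolated) | [Li]Oc1cc(OCc2ccccc2)cc(OCc2ccccc2)c1[Si](C)(C)C | intermediate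
6 | 3,5-bis(benzyloxy)-2-(trimethylsilyl)phenyl trifluoromethanesulfonate | C[Si](C)(C)c1c(OCc2ccccc2)cc(OCc2ccccc2)cc1OS(=O)(=O)C(F)(F)F | intermediate
7 | methyl glycolate | COC(=O)CO | starting material
8 | methyl 2-(methoxymethoxy)acetate | COCOCC(=O)OC | intermediate
9 | 3,4-bis(benzyloxy)benzoic acid | O=C(O)c1ccc(OCc2ccccc2)c(OCc2ccccc2)c1 | starting material
10 | 3,4-bis(benzyloxy)benzoyl chloride | O=C(Cl)c1ccc(OCc2ccccc2)c(OCc2ccccc2)c1 | intermediate
11 | lithium 1-methoxy-2-(methoxymethoxy)ethen-1-olate, chelated geometry with O–Li cis to the methoxymethoxy group (not isolated) | COCO/C=C(/OC)O[Li] | intermediate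
12 | methyl 3-[3,4-bis(benzyloxy)phenyl]-2-(methoxymethoxy)-3-oxopropanoate (racemic) | COCOC(C(=O)OC)C(=O)c1ccc(OCc2ccccc2)c(OCc2ccccc2)c1 | intermediate
13 | cesium (E)-1-[3,4-bis(benzyloxy)phenyl]-3-methoxy-2-(methoxymethoxy)-3-oxoprop-1-en-1-olate, enolate oxygen cis to the ester (not isolated) | COCO/C(C(=O)OC)=C(/O[Cs])c1ccc(OCc2ccccc2)c(OCc2ccccc2)c1 | intermediate
14 | 3,5-bis(benzyloxy)benzyne (not isolated) | C1#CC(OCc2ccccc2)=CC(OCc2ccccc2)=C1 | intermediate
15 | methyl (E)-3-[3,4-bis(benzyloxy)phenyl]-3-[3,5-bis(benzyloxy)-2-cesiophenoxy]-2-(methoxymethoxy)prop-2-enoate (not isolated) | COCO/C(C(=O)OC)=C(/Oc1cc(OCc2ccccc2)cc(OCc2ccccc2)c1[Cs])c1ccc(OCc2ccccc2)c(OCc2ccccc2)c1 | intermediate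
16 | 5,7-bis(benzyloxy)-2-[3,4-bis(benzyloxy)phenyl]-3-(methoxymethoxy)chromen-4-one | COCOc1c(-c2ccc(OCc3ccccc3)c(OCc3ccccc3)c2)oc2cc(OCc3ccccc3)cc(OCc3ccccc3)c2c1=O | intermediate
17 | 5,7-bis(benzyloxy)-2-[3,4-bis(benzyloxy)phenyl]-3-hydroxychromen-4-one | Oc1c(-c2ccc(OCc3ccccc3)c(OCc3ccccc3)c2)oc2cc(OCc3ccccc3)cc(OCc3ccccc3)c2c1=O | intermediate
18 | 5,7-bis(benzyloxy)-2-[3,4-bis(benzyloxy)phenyl]-4-oxochromen-3-yl acetate | CC(=O)Oc1c(-c2ccc(OCc3ccccc3)c(OCc3ccccc3)c2)oc2cc(OCc3ccccc3)cc(OCc3ccccc3)c2c1=O | intermediate
19 | 2-(3,4-dihydroxyphenyl)-5,7-dihydroxy-4-oxochromen-3-yl acetate (quercetin 3-acetate) | CC(=O)Oc1c(-c2ccc(O)c(O)c2)oc2cc(O)cc(O)c2c1=O | intermediate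
20 | 5-hydroxy-4-oxo-7-(sulfooxy)-2-[3,4-bis(sulfooxy)phenyl]chromen-3-yl acetate | CC(=O)Oc1c(-c2ccc(OS(=O)(=O)O)c(OS(=O)(=O)O)c2)oc2cc(OS(=O)(=O)O)cc(O)c2c1=O | target

## Step count and least certain steps

Total step count: 11. Longest linear sequence: 8 steps (steps 1, 2, 3, 7, 8, 9, 10, 11).

**Step 7 (key step, Proposed new method).**
- *What may go wrong:* the most likely failure is attack of the ambident enolate 13 through carbon. The aryl anion then adds to the ketone and the four-membered alkoxide fragments, so the aryne is inserted into the C–C bond and ring C is not closed. A second failure is protonation of the aryl anion of 15 by unreacted 12 before it reaches the ester.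
- *Fallback (known chemistry):* a Baker–Venkataraman sequence that sets out from bromophenol 2, also uses 8 and 10, and comes back to the route at flavonol 17, so that step 8 is not needed. Ester 8 is converted with MeNHOMe·HCl and i-PrMgCl into N-methoxy-2-(methoxymethoxy)-N-methylacetamide F1. Bromophenol 2 is treated with two equivalents of n-BuLi at −78 °C and the O,C-dilithio species is acylated by F1 to give 1-[2,4-bis(benzyloxy)-6-hydroxyphenyl]-2-(methoxymethoxy)ethan-1-one F2. O-Acylation of F2 with acid chloride 10 (pyridine, DMAP) gives 3,5-bis(benzyloxy)-2-[(methoxymethoxy)acetyl]phenyl 3,4-bis(benzyloxy)benzoate F3. KOH in pyridine brings about the acyl shift to 1-[2,4-bis(benzyloxy)-6-hydroxyphenyl]-3-[3,4-bis(benzyloxy)phenyl]-2-(methoxymethoxy)propane-1,3-dione F4. HCl in MeOH/THF then closes ring C by cyclodehydration and removes the methoxymethyl group in the same operation, giving 17.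

**Step 1.**
- *What may go wrong:* bromination at C4 between the two benzyloxy groups, or twofold bromination of the very electron-rich ring, would lower the supply of 2 and give isomers that are hard to separate.
- *Fallback:* a directed ortho-metalation that sets out from phenol 1 and comes back at triflate 6, so that steps 2 and 3 are not needed. Phenol 1 and isopropyl isocyanate (cat. NEt3) give 3,5-bis(benzyloxy)phenyl N-isopropylcarbamate F5. N-Silylation in the flask (TMSOTf, TMEDA), lithiation with n-BuLi/TMEDA at −78 °C between the carbamate and a benzyloxy group, and quenching with Me3SiCl give 3,5-bis(benzyloxy)-2-(trimethylsilyl)phenyl N-isopropylcarbamate F6. Et2NH and DBU in MeCN cleave the carbamate to 3,5-bis(benzyloxy)-2-(trimethylsilyl)phenol F7, which is triflated with PhNTf2 to 6.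

**Step 8.**
- *What may go wrong:* partial loss of the 5-O-benzyl group, which the neighbouring carbonyl makes the most acid-labile of the four, would give a mixture of mono- and di-deprotected flavonols.
- *Fallback:* the double deprotection is made the aim. It sets out from 16 and comes back at 19, so that steps 8 to 10 are replaced. Concentrated HCl in AcOH at 60–70 °C removes both the methoxymethyl and the 5-O-benzyl group to give 7-(benzyloxy)-2-[3,4-bis(benzyloxy)phenyl]-3,5-dihydroxychromen-4-one F8. One equivalent of Ac2O in pyridine at 0 °C acetylates O3 and leaves the chelated C5 hydroxyl, giving 7-(benzyloxy)-2-[3,4-bis(benzyloxy)phenyl]-5-hydroxy-4-oxochromen-3-yl acetate F9. Hydrogenolysis (H2, Pd/C, THF/EtOAc) then gives 19.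

**Step 11.**
- *What may go wrong:* sulfation may stall before the third ester is in place, because the second oxygen of the catechol is hindered and the growing negative charge slows the reaction. The resulting mixture of polyanions is hard to separate. Transfer or loss of the acetyl group under the amine also cannot be excluded.
- *Fallback:* neutral, protected sulfate diesters, setting out from 19 and coming back at 20. Phenol 19 is treated with 2,2,2-trichloroethyl chlorosulfate, NEt3 and DMAP in THF to give 5-hydroxy-4-oxo-7-{[(2,2,2-trichloroethoxy)sulfonyl]oxy}-2-(3,4-bis{[(2,2,2-trichloroethoxy)sulfonyl]oxy}phenyl)chromen-3-yl acetate F10. This compound carries no charge, can be chromatographed on silica and can be re-sulfated if incomplete. Zn dust and HCO2NH4 in MeOH/THF at 0 °C to rt then remove the three trichloroethyl groups reductively to give 20 as its ammonium salt.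

## Further compounds

F1 | step 7 | N-methoxy-2-(methoxymethoxy)-N-methylacetamide | COCOCC(=O)N(C)OC
F2 | step 7 | 1-[2,4-bis(benzyloxy)-6-hydroxyphenyl]-2-(methoxymethoxy)ethan-1-one | COCOCC(=O)c1c(O)cc(OCc2ccccc2)cc1OCc1ccccc1
F3 | step 7 | 3,5-bis(benzyloxy)-2-[(methoxymethoxy)acetyl]phenyl 3,4-bis(benzyloxy)benzoate | COCOCC(=O)c1c(OC(=O)c2ccc(OCc3ccccc3)c(OCc3ccccc3)c2)cc(OCc2ccccc2)cc1OCc1ccccc1
F4 | step 7 | 1-[2,4-bis(benzyloxy)-6-hydroxyphenyl]-3-[3,4-bis(benzyloxy)phenyl]-2-(methoxymethoxy)propane-1,3-dione (racemic) | COCOC(C(=O)c1ccc(OCc2ccccc2)c(OCc2ccccc2)c1)C(=O)c1c(O)cc(OCc2ccccc2)cc1OCc1ccccc1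
F5 | step 1 | 3,5-bis(benzyloxy)phenyl N-isopropylcarbamate | CC(C)NC(=O)Oc1cc(OCc2ccccc2)cc(OCc2ccccc2)c1
F6 | step 1 | 3,5-bis(benzyloxy)-2-(trimethylsilyl)phenyl N-isopropylcarbamate | CC(C)NC(=O)Oc1cc(OCc2ccccc2)cc(OCc2ccccc2)c1[Si](C)(C)C
F7 | step 1 | 3,5-bis(benzyloxy)-2-(trimethylsilyl)phenol | Oc1cc(OCc2ccccc2)cc(OCc2ccccc2)c1[Si](C)(C)C
F8 | step 8 | 7-(benzyloxy)-2-[3,4-bis(benzyloxy)phenyl]-3,5-dihydroxychromen-4-one | Oc1c(-c2ccc(OCc3ccccc3)c(OCc3ccccc3)c2)oc2cc(OCc3ccccc3)cc(O)c2c1=O
F9 | step 8 | 7-(benzyloxy)-2-[3,4-bis(benzyloxy)phenyl]-5-hydroxy-4-oxochromen-3-yl acetate | CC(=O)Oc1c(-c2ccc(OCc3ccccc3)c(OCc3ccccc3)c2)oc2cc(OCc3ccccc3)cc(O)c2c1=O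
F10 | step 11 | 5-hydroxy-4-oxo-7-{[(2,2,2-trichloroethoxy)sulfonyl]oxy}-2-(3,4-bis{[(2,2,2-trichloroethoxy)sulfonyl]oxy}phenyl)chromen-3-yl acetate | CC(=O)Oc1c(-c2ccc(OS(=O)(=O)OCC(Cl)(Cl)Cl)c(OS(=O)(=O)OCC(Cl)(Cl)Cl)c2)oc2cc(OS(=O)(=O)OCC(Cl)(Cl)Cl)cc(O)c2c1=O
A1 | alternative 1 | (E)-3-[3,4-bis(benzyloxy)phenyl]-1-(2,4,6-trihydroxyphenyl)prop-2-en-1-one | O=C(/C=C/c1ccc(OCc2ccccc2)c(OCc2ccccc2)c1)c1c(O)cc(O)cc1O
A2 | alternative 1 | methyl (E)-9-[3,4-bis(benzyloxy)phenyl]-3,5,7-trioxonon-8-enoate | COC(=O)CC(=O)CC(=O)CC(=O)/C=C/c1ccc(OCc2ccccc2)c(OCc2ccccc2)c1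
A3 | alternative 2 | 5,7-bis(benzyloxy)-2-[3,4-bis(benzyloxy)phenyl]-3-[2-(trimethylsilyl)ethoxy]chromen-4-one | C[Si](C)(C)CCOc1c(-c2ccc(OCc3ccccc3)c(OCc3ccccc3)c2)oc2cc(OCc3ccccc3)cc(OCc3ccccc3)c2c1=O
A4 | alternative 2 | 2,4-bis(benzyloxy)-6-{[3,4-bis(benzyloxy)benzoyl]oxy}benzoyl chloride | O=C(Cl)c1c(OCc2ccccc2)cc(OCc2ccccc2)cc1OC(=O)c1ccc(OCc2ccccc2)c(OCc2ccccc2)c1
A5 | alternative 2 | [2-(trimethylsilyl)ethoxy]methylenetriphenylphosphorane | C[Si](C)(C)CCOC=P(c1ccccc1)(c1ccccc1)c1ccccc1
A6 | alternative 3 | 2-[3,4-bis(benzyloxy)phenyl]-5,7-dihydroxychromen-4-one | O=c1cc(-c2ccc(OCc3ccccc3)c(OCc3ccccc3)c2)oc2cc(O)cc(O)c12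
A7 | alternative 3 | phloroglucinol | Oc1cc(O)cc(O)c1
A8 | alternative 3 | ethyl 3-[3,4-bis(benzyloxy)phenyl]-3-oxopropanoate | CCOC(=O)CC(=O)c1ccc(OCc2ccccc2)c(OCc2ccccc2)c1
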